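## Retrosynthetic overview

- The target is the reduction product of its tert-butyl enoate. The only ring, the 14-membered carbocycle, is closed as the last C–C bond, at C5–C6, by carboalumination of a terminal alkyne and intramolecular palladium-catalysed alkenyl–allyl coupling (makes the 4E alkene, keeps 7Z).
- C12–C13 comes from hydroboration of a vinyl group on C1 and B-alkyl Suzuki coupling with (2Z,6E)-7-iodo-3-methylocta-2,6-dien-1-ol, made in two steps from prenol.
- Key disconnection C1–C1': the carbinol carbon is used as a configurationally stable α-oxygenated carbanion (lithiated secondary allylic carbamate) and joined to a secondary alkylboronic ester by boronate formation, 1,2-shift and oxidation. This creates the fully substituted carbinol and links both stereocentres in one operation.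
- C1 configuration comes from (S)-epichlorohydrin; C1' configuration from (−)-sparteine-mediated lithiation–borylation of ethyl 2,4,6-triisopropylbenzoate; the side-chain (E)-enoate from cross-metathesis.
- Ring formation order: all fragments are joined acyclic, then one macrocyclisation (step 10), then ester reduction.

Assumption: the SMILES is read as (1R) carbinol, (R) side-chain methine, ring alkenes 4E,7Z,11E and side-chain alkene E; ring atoms are C1–C14 from the carbinol carbon through the 4,5-alkene, and C1' is the side-chain methine.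

## Route

Step 1
Reactants: 1 1-(trimethylsilyl)prop-1-yne; 2 (S)-epichlorohydrin
Product: 5 trimethyl{4-[(2S)-oxiran-2-yl]but-1-yn-1-yl}silane, via lithiated silylpropyne 3 (not isolated), via lithium chlorohydrin alkoxide 4 (not isolated)
Conditions: nBuLi, TMEDA, THF, −78 to −20 °C; 2 (1.0 equiv), −78 °C to rt, then 40 °C
Reagents that add atoms: none
Why: SN2 opening of the oxirane of 2 at its CH2 by the propargylic lithium reagent followed by Williamson-type closure of the chloro-alkoxide onto the CH2Cl carbon (epoxide relay); no bond to the stereocentre is made or broken, so the configuration of 2 is carried into 5.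

Step 2
Reactants: 5 trimethyl{4-[(2S)-oxiran-2-yl]but-1-yn-1-yl}silane
Product: 7 (3S)-7-(trimethylsilyl)hept-1-en-6-yn-3-ol, via sulfonium betaine 6 (not isolated)
Conditions: Me3S+ I− (3 equiv), nBuLi (2.9 equiv), THF, −10 °C to rt
Reagents that add atoms: trimethylsulfonium iodide, C[S+](C)C.[I-]
Why: Sulfonium-ylide opening of the terminal epoxide at CH2 and ylide-mediated elimination of dimethyl sulfide from the betaine (one-carbon homologation of an epoxide to an allylic alcohol); the carbinol stereocentre is untouched.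

Step 3
Reactants: 7 (3S)-7-(trimethylsilyl)hept-1-en-6-yn-3-ol
Product: 8 (3S)-7-(trimethylsilyl)hept-1-en-6-yn-3-yl N,N-di(propan-2-yl)carbamate
Conditions: NaH, THF, 0 °C; iPr2NCOCl, reflux
Reagents that add atoms: N,N-di(propan-2-yl)carbamoyl chloride, CC(C)N(C(C)C)C(Cl)=O
Why: O-Carbamoylation of the sodium alkoxide (Hoppe carbamate formation) installs the directing and leaving group for step 6 without touching the stereocentre.

Step 4
Reactants: 9 ethyl 2,4,6-tri(propan-2-yl)benzoate; 10 2-(but-3-en-1-yl)-4,4,5,5-tetramethyl-1,3,2-dioxaborolane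
Product: 13 2-[(2R)-hex-5-en-2-yl]-4,4,5,5-tetramethyl-1,3,2-dioxaborolane, via lithiated benzoate 11 (not isolated), via boronate complex 12 (not isolated)
Conditions: sBuLi, (−)-sparteine, Et2O, −78 °C, 5 h; 10, −78 °C; then reflux
Reagents that add atoms: none
Why: Sparteine-mediated asymmetric deprotonation followed by lithiation–borylation (1,2-metallate rearrangement): (−)-sparteine directs removal of the pro-S proton, borylation occurs with retention and the butenyl group migrates with inversion, which gives the (R) secondary boronic ester.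

Step 5
Reactants: 13 2-[(2R)-hex-5-en-2-yl]-4,4,5,5-tetramethyl-1,3,2-dioxaborolane; 14 tert-butyl 2-methylprop-2-enoate
Product: 15 tert-butyl (2E,6R)-2-methyl-6-(4,4,5,5-tetramethyl-1,3,2-dioxaborolan-2-yl)hept-2-enoate
Conditions: second-generation Grubbs catalyst RuCl2(=CHPh)(SIMes)(PCy3) (5 mol%), 14 (5 equiv), CH2Cl2, 40 °C
Reagents that add atoms: none
Why: Olefin cross-metathesis of the terminal alkene with the methacrylate gives the thermodynamically favoured (E)-trisubstituted enoate; the alkylboronic ester and its stereocentre are inert to the ruthenium carbene.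

Step 6
Reactants: 8 (3S)-7-(trimethylsilyl)hept-1-en-6-yn-3-yl N,N-di(propan-2-yl)carbamate; 15 tert-butyl (2E,6R)-2-methyl-6-(4,4,5,5-tetramethyl-1,3,2-dioxaborolan-2-yl)hept-2-enoate
Product: 19 tert-butyl (2E,6R,7S)-7-ethenyl-7-hydroxy-2,6-dimethyl-11-(trimethylsilyl)undec-2-en-10-ynoate, via lithiated carbamate 16 (not isolated), via boronate complex 17 (not isolated), via tertiary boronic ester 18 (not isolated)
Conditions: sBuLi (1.0 equiv), TMEDA, Et2O, −78 °C; 15, −78 °C; MgBr2·OEt2, −78 °C to rt; NaBO3·4H2O, THF/H2O, rt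
Reagents that add atoms: sodium perborate tetrahydrate, [Na+].[O-]OB=O.O.O.O.O
Why: Hoppe–Aggarwal lithiation–borylation in which the carbinol carbon, the acceptor carbon of a conventional ketone disconnection, is used as a configurationally stable α-oxygenated carbanion: deprotonation and borylation of the allylic carbamate proceed with retention, the secondary alkyl group then migrates from boron with retention at its own carbon and inversion at the carbinol carbon while the carbamate leaves, and stereoretentive oxidation gives the tertiary alcohol, so the carbinol centre derives from (S)-8 and the methine centre from (R)-15.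

Step 7
Reactants: 20 3-methylbut-2-en-1-ol; 21 1-bromobut-2-yne
Product: 23 (2Z)-3-methyloct-2-en-6-yn-1-ol, via dilithiated prenol 22 (not isolated)
Conditions: nBuLi (2.2 equiv), TMEDA, Et2O/hexane, 0 °C to rt; 21, THF, −78 °C to rt
Reagents that add atoms: none
Why: Alkoxide-directed allylic lithiation places the second lithium on the methyl group cis to CH2OLi, and SN2 alkylation of this dianion at its terminal carbon by the propargylic bromide fixes the new chain cis to CH2OH (2Z).

Step 8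
Reactants: 23 (2Z)-3-methyloct-2-en-6-yn-1-ol
Product: 25 (2Z,6E)-7-iodo-3-methylocta-2,6-dien-1-ol, via alkenylzirconocene 24 (not isolated)
Conditions: Cp2Zr(H)Cl (3 equiv), THF, rt then 40 °C; I2, 0 °C
Reagents that add atoms: iodine, [I][I]
Why: Hydrozirconation–iodination: syn addition of Zr–H to the internal alkyne, equilibration with excess Cp2Zr(H)Cl to the alkenylzirconium on the methyl-bearing carbon and iodinolysis with retention give the (6E)-iodide, while the (2Z)-alkene is not touched.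

Step 9
Reactants: 19 tert-butyl (2E,6R,7S)-7-ethenyl-7-hydroxy-2,6-dimethyl-11-(trimethylsilyl)undec-2-en-10-ynoate; 25 (2Z,6E)-7-iodo-3-methylocta-2,6-dien-1-ol
Product: 28 tert-butyl (2E,6R,7S,10E,14Z)-7-(but-3-yn-1-yl)-7,16-dihydroxy-2,6,10,14-tetramethylhexadeca-2,10,14-trienoate, via alkylborane 26 (not isolated), via silylalkyne 27 (not isolated)
Conditions: 9-BBN, THF, 0 °C to rt; 25, PdCl2(dppf) (5 mol%), AsPh3, Cs2CO3, DMF/H2O, rt; then K2CO3, MeOH, rt
Reagents that add atoms: none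
Why: Anti-Markovnikov hydroboration of the only monosubstituted alkene, B-alkyl Suzuki–Miyaura coupling with the alkenyl iodide (both alkene geometries retained) and methanolysis of the alkynyl C–Si bond in one pot; no stereocentre is involved.

Step 10
Reactants: 28 tert-butyl (2E,6R,7S,10E,14Z)-7-(but-3-yn-1-yl)-7,16-dihydroxy-2,6,10,14-tetramethylhexadeca-2,10,14-trienoate
Product: 30 tert-butyl (2E,6R)-6-[(1R,4E,7Z,11E)-1-hydroxy-4,8,12-trimethylcyclotetradeca-4,7,11-trien-1-yl]-2-methylhept-2-enoate, via alkenylalane 29 (not isolated)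
Conditions: Me3Al (6 equiv), Cp2ZrCl2 (0.5 equiv), ClCH2CH2Cl, 0 °C to rt; then slow addition to Pd(PPh3)4 (10 mol%), THF, 1 mM, 50 °C
Reagents that add atoms: trimethylaluminium, C[Al](C)C
Why: Proposed new method: zirconium-catalysed syn-carboalumination of the terminal alkyne (Negishi) gives the (E)-alkenylalane with the new methyl on C4, and the palladium catalyst ionises the allylic O–AlMe2 group at the other chain end to a π-allyl complex that is captured intramolecularly at its unsubstituted terminus; Z-geometry is kept because isomerisation would need palladium on the fully substituted allyl carbon, and the closest known reaction is the intermolecular palladium-catalysed coupling of alkenylalanes with allylic electrophiles (O–AlMe2 leaving groups included), of which this is a macrocyclic version.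

Step 11
Reactants: 30 tert-butyl (2E,6R)-6-[(1R,4E,7Z,11E)-1-hydroxy-4,8,12-trimethylcyclotetradeca-4,7,11-trien-1-yl]-2-methylhept-2-enoate
Product: 31 (1R,4E,7Z,11E)-1-[(2R,5E)-7-hydroxy-6-methylhept-5-en-2-yl]-4,8,12-trimethylcyclotetradeca-4,7,11-trien-1-ol
Conditions: iBu2AlH (5 equiv), CH2Cl2, −78 to 0 °C; aqueous potassium sodium tartrate
Reagents that add atoms: none
Why: 1,2-Reduction of the α,β-unsaturated tert-butyl ester by the aluminium hydride gives the (E)-allylic alcohol; the isolated alkenes, the tertiary carbinol and both stereocentres are inert.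

## Compound list

1 | 1-(trimethylsilyl)prop-1-yne | CC#C[Si](C)(C)C | starting material
2 | (S)-epichlorohydrin, (2S)-2-(chloromethyl)oxirane | ClC[C@@H]1CO1 | starting material
3 | 3-lithio-1-(trimethylsilyl)prop-1-yne | [Li]CC#C[Si](C)(C)C | intermediate
4 | lithium (2S)-1-chloro-6-(trimethylsilyl)hex-5-yn-2-olate | C[Si](C)(C)C#CCC[C@H](O[Li])CCl | intermediate
5 | trimethyl{4-[(2S)-oxiran-2-yl]but-1-yn-1-yl}silane | C[Si](C)(C)C#CCC[C@H]1CO1 | intermediate
6 | (3S)-1-(dimethylsulfonio)-7-(trimethylsilyl)hept-6-yn-3-olate | C[Si](C)(C)C#CCC[C@H]([O-])CC[S+](C)C | intermediate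
7 | (3S)-7-(trimethylsilyl)hept-1-en-6-yn-3-ol | C[Si](C)(C)C#CCC[C@H](O)C=C | intermediate
8 | (3S)-7-(trimethylsilyl)hept-1-en-6-yn-3-yl N,N-di(propan-2-yl)carbamate | C[Si](C)(C)C#CCC[C@H](OC(=O)N(C(C)C)C(C)C)C=C | intermediate
9 | ethyl 2,4,6-tri(propan-2-yl)benzoate | CCOC(=O)c1c(C(C)C)cc(C(C)C)cc1C(C)C | starting material
10 | 2-(but-3-en-1-yl)-4,4,5,5-tetramethyl-1,3,2-dioxaborolane | C=CCCB1OC(C)(C)C(C)(C)O1 | starting material
11 | (1S)-1-lithioethyl 2,4,6-tri(propan-2-yl)benzoate (sparteine complex) | [Li][C@@H](C)OC(=O)c1c(C(C)C)cc(C(C)C)cc1C(C)C | intermediate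
12 | lithium (but-3-en-1-yl)[(1S)-1-{[2,4,6-tri(propan-2-yl)benzoyl]oxy}ethyl](pinacolato)borate | [Li+].C=CCC[B-]1(OC(C)(C)C(C)(C)O1)[C@@H](C)OC(=O)c1c(C(C)C)cc(C(C)C)cc1C(C)C | intermediate
13 | 2-[(2R)-hex-5-en-2-yl]-4,4,5,5-tetramethyl-1,3,2-dioxaborolane | CC1(C)OB(OC1(C)C)[C@H](C)CCC=C | intermediate
14 | tert-butyl 2-methylprop-2-enoate | CC(=C)C(=O)OC(C)(C)C | starting material
15 | tert-butyl (2E,6R)-2-methyl-6-(4,4,5,5-tetramethyl-1,3,2-dioxaborolan-2-yl)hept-2-enoate | CC1(C)OB(OC1(C)C)[C@H](C)CC/C=C(\C)C(=O)OC(C)(C)C | intermediate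
16 | (3S)-3-lithio-7-(trimethylsilyl)hept-1-en-6-yn-3-yl N,N-di(propan-2-yl)carbamate | C[Si](C)(C)C#CCC[C@]([Li])(OC(=O)N(C(C)C)C(C)C)C=C | intermediate
17 | lithium {(3S)-3-[(dipropan-2-ylcarbamoyl)oxy]-7-(trimethylsilyl)hept-1-en-6-yn-3-yl}[(2R,5E)-7-tert-butoxy-6-methyl-7-oxohept-5-en-2-yl](pinacolato)borate | [Li+].C[Si](C)(C)C#CCC[C@]([B-]1([C@H](C)CC/C=C(\C)C(=O)OC(C)(C)C)OC(C)(C)C(C)(C)O1)(OC(=O)N(C(C)C)C(C)C)C=C | intermediate
18 | tert-butyl (2E,6R,7R)-7-ethenyl-2,6-dimethyl-7-(4,4,5,5-tetramethyl-1,3,2-dioxaborolan-2-yl)-11-(trimethylsilyl)undec-2-en-10-ynoate | C[Si](C)(C)C#CCC[C@@](B1OC(C)(C)C(C)(C)O1)([C@H](C)CC/C=C(\C)C(=O)OC(C)(C)C)C=C | intermediate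
19 | tert-butyl (2E,6R,7S)-7-ethenyl-7-hydroxy-2,6-dimethyl-11-(trimethylsilyl)undec-2-en-10-ynoate | C[Si](C)(C)C#CCC[C@@](O)([C@H](C)CC/C=C(\C)C(=O)OC(C)(C)C)C=C | intermediate
20 | 3-methylbut-2-en-1-ol | CC(C)=CCO | starting material
21 | 1-bromobut-2-yne | CC#CCBr | starting material
22 | lithium (2Z)-4-lithio-3-methylbut-2-en-1-olate | [Li]C/C(C)=C\CO[Li] | intermediate
23 | (2Z)-3-methyloct-2-en-6-yn-1-ol | OC/C=C(/C)CCC#CC | intermediate
24 | chlorido{(2E,6Z)-8-[(chloridozirconocenyl)oxy]-6-methylocta-2,6-dien-2-yl}zirconocene | C/C(=C\CC/C(C)=C\CO[Zr](Cl)(C1C=CC=C1)C1C=CC=C1)[Zr](Cl)(C1C=CC=C1)C1C=CC=C1 | intermediate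
25 | (2Z,6E)-7-iodo-3-methylocta-2,6-dien-1-ol | OC/C=C(/C)CC/C=C(\C)I | intermediate
26 | tert-butyl (2E,6R,7R)-7-[2-(9-borabicyclo[3.3.1]nonan-9-yl)ethyl]-7-hydroxy-2,6-dimethyl-11-(trimethylsilyl)undec-2-en-10-ynoate | C[Si](C)(C)C#CCC[C@@](O)([C@H](C)CC/C=C(\C)C(=O)OC(C)(C)C)CCB1C2CCCC1CCC2 | intermediate
27 | tert-butyl (2E,6R,7R,10E,14Z)-7,16-dihydroxy-2,6,10,14-tetramethyl-7-[4-(trimethylsilyl)but-3-yn-1-yl]hexadeca-2,10,14-trienoate | C[Si](C)(C)C#CCC[C@@](O)([C@H](C)CC/C=C(\C)C(=O)OC(C)(C)C)CC/C(C)=C/CC/C(C)=C\CO | intermediate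
28 | tert-butyl (2E,6R,7S,10E,14Z)-7-(but-3-yn-1-yl)-7,16-dihydroxy-2,6,10,14-tetramethylhexadeca-2,10,14-trienoate | C#CCC[C@@](O)([C@H](C)CC/C=C(\C)C(=O)OC(C)(C)C)CC/C(C)=C/CC/C(C)=C\CO | intermediate
29 | tert-butyl (2E,6R,7R,10E,14Z)-7,16-bis[(dimethylalumanyl)oxy]-7-[(3E)-4-(dimethylalumanyl)-3-methylbut-3-en-1-yl]-2,6,10,14-tetramethylhexadeca-2,10,14-trienoate | C[Al](C)/C=C(\C)CC[C@@](O[Al](C)C)([C@H](C)CC/C=C(\C)C(=O)OC(C)(C)C)CC/C(C)=C/CC/C(C)=C\CO[Al](C)C | intermediate
30 | tert-butyl (2E,6R)-6-[(1R,4E,7Z,11E)-1-hydroxy-4,8,12-trimethylcyclotetradeca-4,7,11-trien-1-yl]-2-methylhept-2-enoate | C/C1=C/C/C=C(\C)CC[C@@](O)([C@H](C)CC/C=C(\C)C(=O)OC(C)(C)C)CC/C(C)=C/CC1 | intermediate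
31 | (1R,4E,7Z,11E)-1-[(2R,5E)-7-hydroxy-6-methylhept-5-en-2-yl]-4,8,12-trimethylcyclotetradeca-4,7,11-trien-1-ol | C/C1=C/C/C=C(\C)CC[C@@](O)([C@H](C)CC/C=C(\C)CO)CC/C(C)=C/CC1 | target

## Step count and risks

Total step count: 11. Longest linear sequence: 7 steps (1, 2, 3, 6, 9, 10, 11).

Three steps most likely to fail:

Step 6. The lithiated carbamate 16 carries an unsubstituted vinyl terminus and may be borylated there instead of at the carbinol carbon, and the hindered complex 17 may revert instead of rearranging. The fallback builds the carbinol centre by olefination and Sharpless epoxidation; it sets out from 15 and returns at 19. 2-Lithio-3-[(tert-butyldimethylsilyl)oxy]prop-1-ene (from the bromide and tBuLi) is added to 15, followed by I2 and NaOMe (Zweifel olefination, retention at the methine), to give tert-butyl (2E,6R)-7-({[tert-butyl(dimethyl)silyl]oxy}methyl)-2,6-dimethylocta-2,7-dienoate F1. Bu4NF gives tert-butyl (2E,6R)-7-(hydroxymethyl)-2,6-dimethylocta-2,7-dienoate F2. Sharpless asymmetric epoxidation (Ti(OiPr)4, D-(−)-diethyl tartrate, tBuOOH) with in situ tosylation (TsCl, Et3N) gives tert-butyl (2E,6R)-2-methyl-6-[(2S)-2-({[(4-methylphenyl)sulfonyl]oxy}methyl)oxiran-2-yl]hept-2-enoate F3. The lithiated silylpropyne 3 with BF3·OEt2 opens the oxirane at CH2 and NaH closes the tertiary alkoxide onto the tosylate to give tert-butyl (2E,6R)-2-methyl-6-{(2R)-2-[4-(trimethylsilyl)but-3-yn-1-yl]oxiran-2-yl}hept-2-enoate F4. Dimethylsulfonium methylide, as in step 2, converts F4 into 19.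

Step 10. The macrocyclic alkenylalane–allyl coupling through an O–AlMe2 leaving group is unprecedented at this ring size and may give oligomers or partial Z to E leakage. The fallback closes the same C5–C6 bond by a Stille reaction; it sets out from 28 and returns at 30. Carboalumination as in step 10 (via 29) but quenched with I2 gives tert-butyl (2E,6R,7R,10E,14Z)-7,16-dihydroxy-7-[(3E)-4-iodo-3-methylbut-3-en-1-yl]-2,6,10,14-tetramethylhexadeca-2,10,14-trienoate F5. (Me3Sn)2 with Pd(PPh3)4 gives tert-butyl (2E,6R,7R,10E,14Z)-7,16-dihydroxy-2,6,10,14-tetramethyl-7-[(3E)-3-methyl-4-(trimethylstannyl)but-3-en-1-yl]hexadeca-2,10,14-trienoate F6. MsCl and Et3N, then LiCl, convert the primary allylic alcohol into tert-butyl (2E,6R,7R,10E,14Z)-16-chloro-7-hydroxy-2,6,10,14-tetramethyl-7-[(3E)-3-methyl-4-(trimethylstannyl)but-3-en-1-yl]hexadeca-2,10,14-trienoate F7. Stille macrocyclisation (Pd2(dba)3, AsPh3, THF, high dilution) gives 30.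

Step 7. The prenol dianion 22 may be alkylated at its inner carbon or give E/Z mixtures. The fallback makes the (Z)-alkene by enol phosphate–cuprate coupling; it sets out from 21 and returns at 23. The dianion of methyl acetoacetate (NaH, then nBuLi) is alkylated with 21 to give methyl 3-oxooct-6-ynoate F8. ClP(O)(OEt)2, Et3N and DMAP in DMPU give methyl (2E)-3-[(diethoxyphosphoryl)oxy]oct-2-en-6-ynoate F9. Me2CuLi replaces the phosphate with retention to give methyl (2Z)-3-methyloct-2-en-6-ynoate F10. iBu2AlH reduces F10 to 23.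

Further compounds
F1 | step 6 | tert-butyl (2E,6R)-7-({[tert-butyl(dimethyl)silyl]oxy}methyl)-2,6-dimethylocta-2,7-dienoate | C=C(CO[Si](C)(C)C(C)(C)C)[C@H](C)CC/C=C(\C)C(=O)OC(C)(C)C
F2 | step 6 | tert-butyl (2E,6R)-7-(hydroxymethyl)-2,6-dimethylocta-2,7-dienoate | C=C(CO)[C@H](C)CC/C=C(\C)C(=O)OC(C)(C)C
F3 | step 6 | tert-butyl (2E,6R)-2-methyl-6-[(2S)-2-({[(4-methylphenyl)sulfonyl]oxy}methyl)oxiran-2-yl]hept-2-enoate | Cc1ccc(cc1)S(=O)(=O)OC[C@@]1(CO1)[C@H](C)CC/C=C(\C)C(=O)OC(C)(C)C
F4 | step 6 | tert-butyl (2E,6R)-2-methyl-6-{(2R)-2-[4-(trimethylsilyl)but-3-yn-1-yl]oxiran-2-yl}hept-2-enoate | C[Si](C)(C)C#CCC[C@]1(CO1)[C@H](C)CC/C=C(\C)C(=O)OC(C)(C)C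
F5 | step 10 | tert-butyl (2E,6R,7R,10E,14Z)-7,16-dihydroxy-7-[(3E)-4-iodo-3-methylbut-3-en-1-yl]-2,6,10,14-tetramethylhexadeca-2,10,14-trienoate | I/C=C(\C)CC[C@@](O)([C@H](C)CC/C=C(\C)C(=O)OC(C)(C)C)CC/C(C)=C/CC/C(C)=C\CO
F6 | step 10 | tert-butyl (2E,6R,7R,10E,14Z)-7,16-dihydroxy-2,6,10,14-tetramethyl-7-[(3E)-3-methyl-4-(trimethylstannyl)but-3-en-1-yl]hexadeca-2,10,14-trienoate | C[Sn](C)(C)/C=C(\C)CC[C@@](O)([C@H](C)CC/C=C(\C)C(=O)OC(C)(C)C)CC/C(C)=C/CC/C(C)=C\CO
F7 | step 10 | tert-butyl (2E,6R,7R,10E,14Z)-16-chloro-7-hydroxy-2,6,10,14-tetramethyl-7-[(3E)-3-methyl-4-(trimethylstannyl)but-3-en-1-yl]hexadeca-2,10,14-trienoate | C[Sn](C)(C)/C=C(\C)CC[C@@](O)([C@H](C)CC/C=C(\C)C(=O)OC(C)(C)C)CC/C(C)=C/CC/C(C)=C\CCl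
F8 | step 7 | methyl 3-oxooct-6-ynoate | CC#CCCC(=O)CC(=O)OC
F9 | step 7 | methyl (2E)-3-[(diethoxyphosphoryl)oxy]oct-2-en-6-ynoate | CCOP(=O)(OCC)O/C(CCC#CC)=C/C(=O)OC
F10 | step 7 | methyl (2Z)-3-methyloct-2-en-6-ynoate | COC(=O)/C=C(/C)CCC#CC
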